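(Readings and results were computed on assumed constants; scatter was added.)

**The clock.** Minutes are the unit to carry from these runs. The turnover clock T is the time in which Sbt falls by a factor e, taken as a pseudo-first-order time constant: Sbt present over its rate of loss. The flasks and the questions stand here:

| flask | Sbt | Ptn | Ctl | Pdt | time |
|---|---|---|---|---|---|
| south | 80.0 mM | 240 mM | 8.00 mM |  |  |
| west | 40.0 mM | 200 mM | 8.00 mM |  |  |
| east | 80.0 mM | 240 mM | 8.00 mM | 40.0 mM |  |
| south-east | 80.0 mM | 120 mM | 8.00 mM |  |  |
| south-west | 80.0 mM | 240 mM | 3.20 mM |  | 56 min |

- south run (time / min: [Pdt] / mM): 4.3: 10.41; 13: 27.96; 25: 45.32; 39: 59.00; 56: 68.13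
- west run (time / min: [Pdt] / mM): 4.3: 5.80; 13: 14.28; 25: 23.38; 39: 30.04; 56: 34.69
- east run (time / min: [Pdt] / mM): 4.3: 50.74; 13: 67.75; 25: 85.62; 39: 98.62; 56: 108.82
- south-east run (time / min: [Pdt] / mM): 4.3: 6.92; 13: 18.52; 25: 31.28; 39: 42.52; 56: 52.21

(each reading ± 0.2 mM)

- Overall: Sbt + Ptn -> Pdt, with Ctl as catalyst.
- Constant volume, constant temperature.
- What is held in complexes is read along with the free species.
- "The second partner" is Ptn.
- An order is taken over about fifteen percent of the charge, up and down.

- how the opening rate goes with [Sbt] round the charge of the south run: the exponent of the rate at two percent of Sbt gone to Pdt (one fixed amount of Pdt, the same in the runs compared)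
- how the opening rate goes with [Ptn] round the charge of the south run: the exponent of the rate at two percent of Sbt gone to Pdt
- the west run starts with 40.0 mM less of Sbt and of Ptn than the south run, and with no Pdt. Compared where both hold the same amount of Sbt, once fifteen percent of what the west run was charged with has turned into Pdt, is the west run faster, slower or alike (within a tenth)?
- Pdt in the south-west run at 56 min, as a share of the Sbt charged
- which of these the readings show (the second partner pairs with itself / nothing beyond the main steps / the catalyst wakes slowly / the product speeds the reaction)

**Opening reading.** Read from one point of a run, T is the time of that reading over the ln of the Sbt charged divided by the Sbt left, which is the charge less the Pdt made. The south run holds 10.41 mM of Pdt at 4.3 min, so its opening clock is 30.8 min. The south-east run, with Ptn at 120 mM instead of 240 mM, holds 6.92 mM at the same time, and its clock of 47.5 min is longer by a factor 1.54. The east run, charged with 40.0 mM of Pdt, has made 45.6 mM at 25 min, against 45.32 mM in the south run, so the clock is carried with no term for added Pdt.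

**First estimate.** The south-west run holds 3.20 mM of Ctl against 8.00 mM. With the clock taken as inverse in Ctl, it stretches to 77.1 min. Then 56 min gives a share of 51.6%.

**Weak link.** That clock belongs to the opening, while the south-west run ends far from its opening. The south run gives a better reading: at 25 min it holds 45.32 mM of Pdt, which is 56.6% of the Sbt charged, so the clock over that longer stretch is 29.9 min. This is shorter than the opening clock. Scaled by Ctl it becomes 74.8 min, and the share at 56 min comes to 52.7%, the number to commit to.

**Forecast.** The forecast, reading the rate as “ordinary catalyst saturation”, gave orders of 0.68 in Sbt and 0.55 in Ptn, the west run alike, a share of 52.6% (range 49% to 55%), and "nothing beyond the main steps".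

**Result.** The simulation gives orders of 0.68 in Sbt and 0.61 in Ptn, the west run alike, a share of 53.5%, and "the second partner pairs with itself".

    Ctl + Sbt ⇌ Ctl.Sbt, settled at all times (5.390 /M)
    Ctl.Sbt + Ptn ⇌ Ctl.Sbt.Ptn, settled at all times (2.200 /M)
    Ctl.Sbt.Ptn → Pdt + Ctl (4.818 /min)
    2 Ptn ⇌ Ptn2, settled at all times (5.230 /M)

**Pairing.** Read back from the south-west run, the clock is 73.2 min, against 74.8 min reckoned from the south clock of 29.9 min. The same flask without the tying up of Ptn as Ptn2 reaches 78.5%, a clock of 36.5 min. The south-west clock is thus twice as long on account of that pairing. The pairing also takes the order in Ptn from 0.87 down to 0.61.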